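**Remark on the chemistry (assumption).** The target has no stereocentre, no stereogenic axis and no C=C bond outside its arenes, so it is achiral and "the single enantiomer" is the compound itself. The sp3 ring carbon of 8 and 12 is a stereocentre; both are carried as racemates, and the centre is erased when ring B becomes aromatic.

**Route in one sentence.** Ring B is assembled with all six substituents in place by a thermal cyclobutenone/ynol-ether benzannulation of a 2,3,4-trisubstituted cyclobutenone with a benzyl-substituted methoxyalkyne. This sentence does not describe the obvious route, which is benzylation of a preformed bibenzyl.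

## Structural features

The target is a bibenzyl: ring A, a 3-methoxyphenyl group, is joined through a CH2–CH2 bridge to ring B. Ring B is a hexasubstituted benzene; numbered from the bridge carbon it carries the bridge at C1, 4-hydroxybenzyl groups at C2, C4 and C6, a free OH at C3 and OMe at C5. There are no stereocentres, so nothing has to be controlled in three dimensions. The fragile features are the four phenols and the three 4-hydroxybenzyl–arene bonds (latent p-quinone methides), which argue for unveiling the phenols last under neutral conditions. The real difficulty is ring B: six substituents in a fixed order, three identical benzyl groups on alternating carbons, and two oxygens differentiated as OH and OMe, all next to four other electron-rich rings that must stay untouched. The key step exploits the fact that ring B is a phenol (C3–OH) with an alkoxy group meta to it (C5–OMe) and an alkylated carbon between them (C4). C4–C5 is the two-carbon unit of a benzyl-substituted methoxyalkyne, and C3(=O), C2, C1 and C6 are the four carbons of a cyclobutenone into whose C3–C6 bond that alkyne can be inserted. Each of C2, C4 and C6 then arrives with its benzyl group already attached, and the OH/OMe distinction follows from the origin of the two oxygens (ketene carbonyl versus alkyne ether).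

## Logic of the disconnections

**18 ⇒ 17.** The three O–CH2Ph bonds of the outer phenols are cut (in the forward sense, three O–H bonds are formed). The free 4-hydroxybenzyl groups are quinone-methide precursors and would not survive bases, acid chlorides or organometallics. The gain is a robust, non-acidic intermediate. The demand is a neutral deprotection that touches no C–C bond; 17 has no other reducible group.

**17 ⇒ 12 + 4 (key).** Ring B is cut at C3–C4 and C5–C6; the C2–C3 bond is opened and re-closed during the forward cascade. This turns a hexasubstituted arene into a four-membered ring carrying C3(=O), C2, C1, C6 with their three substituents, plus an alkyne carrying the C4 benzyl group and the C5 methoxy group. The gain is the whole substitution problem of ring B, including the OH/OMe differentiation, in one atom-economical operation. The demand is a regioselective [2+2] union of a fully substituted vinylketene with an internal ynol ether, followed by two electrocyclic events under purely thermal conditions.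

**12 ⇒ 8 + 10 (from 9).** The bond between C1 of ring B (C3 of the four-membered ring) and the bridge CH2 is cut, with transposition of the carbonyl group. This removes ring A with its two-carbon arm and leaves a vinylogous ester. The demand is carbonyl addition without enolisation, then hydrolysis. Because C2 and C4 of 8 carry the same benzyl group, 1,2-addition/transposition and 1,4-addition/elimination give the same constitution, so the regiochemistry of the addition is not critical.

**8 ⇒ 4 + 7 (from 6, from 5).** The two ring bonds formed by a ketene/ynol-ether [2+2] are cut (carbonyl carbon to benzyl-bearing alkyne carbon, and ketene α-carbon to methoxy-bearing alkyne carbon). The gain is that the four-membered ring comes from the same alkyne 4 that serves in the key step and from an acid chloride one step from a commercial acid. The demand is that 7, made in the flask, is trapped by 4 faster than it dimerises; the regiochemistry is set by the polarity of the partners.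

**4 ⇒ 3 (from 1) + 2.** The propargylic C(sp)–CH2 bond is cut. This leads to two commercial compounds. The demand is an SN2 alkylation of an alkoxyacetylide by a benzylic bromide without isomerisation of the doubly activated CH2 group of the product.

## Other disconnections considered

**Alternative 1:** (the first that comes to mind, and the presumed biosynthesis) Cut the three aryl–CH2 bonds at C2, C4 and C6 of ring B. The forward key step is a triple Friedel–Crafts alkylation of the bibenzyl A1 (3-methoxy-5-[2-(3-methoxyphenyl)ethyl]phenol) by the p-quinone methide A3, generated from 4-hydroxybenzyl alcohol A2, giving 18 directly. It is very short, but neither the number nor the position of the alkylations is set by the substrate. Ring A of A1 is also activated by its methoxy group. Every 4-hydroxyphenyl ring that is introduced is itself a phenol with two open ortho positions and reacts with A3 as in phenol–formaldehyde oligomerisation. The third alkylation must occur on an already crowded ring. The chosen plan makes none of these bonds by substitution, so the question of site and count does not arise.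

**Alternative 2:** Cut the central CH2–CH2 bond of the bridge. The forward key step is a union of two carbons of like polarity, a nickel-catalysed reductive cross-electrophile coupling (or a mixed Kolbe electrolysis of the corresponding arylacetic acids) of the pentasubstituted benzyl bromide A4 with 3-methoxybenzyl bromide A5, giving the tetrabenzyl ether A6 and then 18. The bond cut is the easiest one in the molecule: A4 still contains the complete hexasubstituted ring, so the real difficulty is only moved into its synthesis. Two benzylic halides of similar reactivity should also give statistical homo- and cross-coupling, and the CH2Br group of A4 is flanked by two ortho benzyl groups. The route would be longer and the key step would settle little.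

**Alternative 3:** Cut the aromaticity of ring B. The precursor is the cyclohexane-1,3-dione A7 carrying the arylethyl arm at C5; it is benzylated three times with 2 (at C2, then at C4 and C6 through vinylogous-ester enolates) to give A8. Oxidative aromatisation with iodine in methanol would convert A8 into the resorcinol monomethyl ether 17. The idea is sound and sets OH/OMe during aromatisation. It needs three separate enolate alkylations, with C- versus O-alkylation at C2 and two alkylations next to the C5 substituent, plus protection and deprotection of the dione. No single step carries the difficulty, and iodine could also attack the electron-rich rings. The step count would be roughly double that of the chosen plan.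

Key step: step 5

## Steps

**Step 1**
Reactants: 1 2-chloro-1,1-dimethoxyethane; 2 4-(benzyloxy)benzyl bromide
Product: 4 1-(benzyloxy)-4-(3-methoxyprop-2-yn-1-yl)benzene, via lithium methoxyacetylide 3 (not isolated)
Conditions: 1 (1.5 equiv), LDA (4.5 equiv), THF, −78 → 0 °C; then DMPU, 2 (1.0 equiv), −78 °C → rt; Et3N-deactivated silica
Reagents that add atoms: none
Why: Three equivalents of LDA convert 1 by two eliminations (MeOH, then HCl) and deprotonation into acetylide 3, which is alkylated in an SN2 reaction by the activated benzylic bromide 2 in a dipolar cosolvent; the hindered amine set free should not compete for 2, and the benzyl ether is inert.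

**Step 2**
Reactants: 5 3-[4-(benzyloxy)phenyl]propanoic acid
Product: 6 3-[4-(benzyloxy)phenyl]propanoyl chloride
Conditions: (COCl)2 (1.3 equiv), DMF (cat.), CH2Cl2, 0 °C → rt; concentrate, use crude
Reagents that add atoms: oxalyl chloride, O=C(Cl)C(=O)Cl
Why: Standard acid chloride formation through the Vilsmeier-type chloroiminium catalyst; the aryl benzyl ether is stable to these conditions.

**Step 3**
Reactants: 6 3-[4-(benzyloxy)phenyl]propanoyl chloride; 4 1-(benzyloxy)-4-(3-methoxyprop-2-yn-1-yl)benzene
Product: 8 2,4-bis[4-(benzyloxy)benzyl]-3-methoxycyclobut-2-en-1-one (racemic), via aldoketene 7 (not isolated)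
Conditions: 4 (1.0 equiv), 6 (1.4 equiv), Et3N (1.6 equiv, syringe pump), CH2Cl2, 0 °C → rt
Reagents that add atoms: none
Why: Dehydrochlorination of 6 gives aldoketene 7, which undergoes the regioselective ketene/ynol-ether [2+2] cycloaddition (the nucleophilic benzyl-bearing alkyne carbon bonds to the ketene carbonyl carbon), the standard entry to 3-alkoxycyclobutenones; slow addition of base keeps 7 dilute against dimerisation, and the new sp3 centre forms as the racemate.

**Step 4**
Reactants: 8 2,4-bis[4-(benzyloxy)benzyl]-3-methoxycyclobut-2-en-1-one; 9 1-(2-bromoethyl)-3-methoxybenzene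
Product: 12 2,4-bis[4-(benzyloxy)benzyl]-3-[2-(3-methoxyphenyl)ethyl]cyclobut-2-en-1-one (racemic), via Grignard reagent 10 (not isolated), via cyclobutenol adduct 11 (not isolated)
Conditions: 9, Mg, I2 (cat.), THF, rt; add to 8, THF, −78 → 0 °C; then 1 M HCl, THF, 0 °C → rt
Reagents that add atoms: water, O
Why: Stork–Danheiser-type carbonyl transposition of a vinylogous ester: Grignard addition to the carbonyl (enolisation would give an antiaromatic cyclobutadienolate and is disfavoured), then acid ionises the tertiary allylic alcohol and hydrolyses the enol ether with loss of methanol; since C2 and C4 of 8 bear the same group, any 1,4-addition/elimination converges on the same compound 12.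

**Step 5**
Reactants: 12 2,4-bis[4-(benzyloxy)benzyl]-3-[2-(3-methoxyphenyl)ethyl]cyclobut-2-en-1-one; 4 1-(benzyloxy)-4-(3-methoxyprop-2-yn-1-yl)benzene
Product: 17 2,4,6-tris[4-(benzyloxy)benzyl]-3-methoxy-5-[2-(3-methoxyphenyl)ethyl]phenol, via vinylketene 13 (not isolated), via vinylcyclobutenone 14 (not isolated), via dienylketene 15 (not isolated), via cyclohexadienone 16 (not isolated)
Conditions: 4 (1.5 equiv), PhMe (0.5 M), 80 °C then 110 °C, sealed tube, Ar
Reagents that add atoms: none
Why: Heating opens 12 by conrotatory 4π-electrocyclic ring opening to vinylketene 13, the benzyl group on the sp3 carbon rotating outward so that H takes the inside position of the diene terminus. The ketene C=C of 13 then adds ynol ether 4 in a [2+2] cycloaddition, the nucleophilic benzyl-bearing alkyne carbon bonding to the ketene carbonyl carbon (ring B C3–C4) and the methoxy-bearing carbon to the ketene α-carbon (C5–C6), to give 14. 14 opens again (4π) to dienylketene 15, which closes ring B by a thermal disrotatory 6π-electrocyclisation (bond C2–C3) to cyclohexadienone 16, and enolisation gives phenol 17. The closest known reaction type is the Danheiser benzannulation of cyclobutenones with heteroatom-substituted alkynes, applied here to a fully substituted case. Ring B is the only ring that remains; the four-membered ring of 14 is formed by [2+2] and consumed. No stereocentre survives, because the sp3 centres of 12, 14 and 16 are erased on aromatisation, so racemic 12 suffices. The selectivity needed is the regiochemistry of the [2+2] step; it is secured by the polarisation of the ynol ether, which places OMe meta to the new OH and fixes the order benzyl/OH/benzyl/OMe/benzyl/chain around the ring. The methyl ynol ether has no β-hydrogen for the thermal retro-ene loss that affects higher alkoxyalkynes, and the 2,6-disubstituted phenol formed should be too hindered to trap 13.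

**Step 6**
Reactants: 17 2,4,6-tris[4-(benzyloxy)benzyl]-3-methoxy-5-[2-(3-methoxyphenyl)ethyl]phenol
Product: 18 2,4,6-tris(4-hydroxybenzyl)-3-methoxy-5-[2-(3-methoxyphenyl)ethyl]phenol (CNP0285788.0)
Conditions: H2 (1 atm), 10% Pd/C, EtOAc–MeOH (1:1), rt
Reagents that add atoms: none
Why: Hydrogenolysis of three aryl benzyl ethers over palladium under neutral conditions; the diarylmethane C–C bonds, aryl methyl ethers and arenes are inert, and no stereocentre is involved.

## Compound list

1 | 2-chloro-1,1-dimethoxyethane | ClCC(OC)OC | starting material
2 | 4-(benzyloxy)benzyl bromide | BrCc1ccc(OCc2ccccc2)cc1 | starting material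
3 | lithium methoxyacetylide | COC#C[Li] | intermediate
4 | 1-(benzyloxy)-4-(3-methoxyprop-2-yn-1-yl)benzene | COC#CCc1ccc(OCc2ccccc2)cc1 | intermediate
5 | 3-[4-(benzyloxy)phenyl]propanoic acid | OC(=O)CCc1ccc(OCc2ccccc2)cc1 | starting material
6 | 3-[4-(benzyloxy)phenyl]propanoyl chloride | ClC(=O)CCc1ccc(OCc2ccccc2)cc1 | intermediate
7 | 4-[4-(benzyloxy)phenyl]buta-1,2-dien-1-one (aldoketene) | O=C=CCc1ccc(OCc2ccccc2)cc1 | intermediate
8 | 2,4-bis[4-(benzyloxy)benzyl]-3-methoxycyclobut-2-en-1-one (racemic) | COC1=C(Cc2ccc(OCc3ccccc3)cc2)C(=O)C1Cc1ccc(OCc2ccccc2)cc1 | intermediate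
9 | 1-(2-bromoethyl)-3-methoxybenzene | COc1cccc(CCBr)c1 | starting material
10 | [2-(3-methoxyphenyl)ethyl]magnesium bromide | COc1cccc(CC[Mg]Br)c1 | intermediate
11 | 2,4-bis[4-(benzyloxy)benzyl]-3-methoxy-1-[2-(3-methoxyphenyl)ethyl]cyclobut-2-en-1-ol (mixture of diastereomers, formed as its magnesium alkoxide) | COC1=C(Cc2ccc(OCc3ccccc3)cc2)C(O)(CCc2cccc(OC)c2)C1Cc1ccc(OCc2ccccc2)cc1 | intermediate
12 | 2,4-bis[4-(benzyloxy)benzyl]-3-[2-(3-methoxyphenyl)ethyl]cyclobut-2-en-1-one (racemic) | O=C1C(Cc2ccc(OCc3ccccc3)cc2)=C(CCc2cccc(OC)c2)C1Cc1ccc(OCc2ccccc2)cc1 | intermediate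
13 | (3E)-2-[4-(benzyloxy)benzyl]-5-[4-(benzyloxy)phenyl]-3-[2-(3-methoxyphenyl)ethyl]penta-1,3-dien-1-one (vinylketene) | O=C=C(Cc1ccc(OCc2ccccc2)cc1)/C(CCc1cccc(OC)c1)=C/Cc1ccc(OCc2ccccc2)cc1 | intermediate
14 | 2,4-bis[4-(benzyloxy)benzyl]-3-methoxy-4-{(2E)-1-[4-(benzyloxy)phenyl]-5-(3-methoxyphenyl)pent-2-en-3-yl}cyclobut-2-en-1-one (racemic) | COC1=C(Cc2ccc(OCc3ccccc3)cc2)C(=O)C1(Cc2ccc(OCc3ccccc3)cc2)/C(CCc2cccc(OC)c2)=C/Cc2ccc(OCc3ccccc3)cc2 | intermediate
15 | (3E,5E)-2,4-bis[4-(benzyloxy)benzyl]-7-[4-(benzyloxy)phenyl]-3-methoxy-5-[2-(3-methoxyphenyl)ethyl]hepta-1,3,5-trien-1-one (dienylketene, ketene and alkenyl groups cis on the central C=C) | O=C=C(Cc1ccc(OCc2ccccc2)cc1)/C(OC)=C(Cc1ccc(OCc2ccccc2)cc1)\C(CCc1cccc(OC)c1)=C\Cc1ccc(OCc2ccccc2)cc1 | intermediate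
16 | 2,4,6-tris[4-(benzyloxy)benzyl]-3-methoxy-5-[2-(3-methoxyphenyl)ethyl]cyclohexa-2,4-dien-1-one (racemic) | COC1=C(Cc2ccc(OCc3ccccc3)cc2)C(=O)C(Cc2ccc(OCc3ccccc3)cc2)C(CCc2cccc(OC)c2)=C1Cc1ccc(OCc2ccccc2)cc1 | intermediate
17 | 2,4,6-tris[4-(benzyloxy)benzyl]-3-methoxy-5-[2-(3-methoxyphenyl)ethyl]phenol | COc1cccc(CCc2c(Cc3ccc(OCc4ccccc4)cc3)c(O)c(Cc3ccc(OCc4ccccc4)cc3)c(OC)c2Cc2ccc(OCc3ccccc3)cc2)c1 | intermediate
18 | 2,4,6-tris(4-hydroxybenzyl)-3-methoxy-5-[2-(3-methoxyphenyl)ethyl]phenol (CNP0285788.0, achiral) | COc1cccc(CCc2c(Cc3ccc(O)cc3)c(O)c(Cc3ccc(O)cc3)c(OC)c2Cc2ccc(O)cc2)c1 | target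

## Step count and risk

Total step count: 6. Longest linear sequence: 5 steps (step 1 or step 2, then steps 3, 4, 5, 6). Compound 4 is used twice, in steps 3 and 5.

**Step 5 (key step).** The bimolecular [2+2] capture of the fully substituted vinylketene by the internal ynol ether must create a quaternary carbon next to the methoxy-bearing carbon. If this capture is slow, reversible re-closure to 12, ketene self-condensation and acylation of the product phenol could take over, and prolonged heating could degrade the excess ynol ether. Fallback, setting out from 12 and 3 and coming back at 17: 12 is heated with the unhindered terminal ynol ether methoxyacetylene F1, set free from 3 by one equivalent of acetic acid and used as a solution. This should give 2,4-bis[4-(benzyloxy)benzyl]-5-methoxy-3-[2-(3-methoxyphenyl)ethyl]phenol F2, in which only C4 of ring B is open. Friedel–Crafts benzylation of F2 with 2 (ZnCl2, CH2Cl2, 0 °C) at this position, ortho to both OH and OMe, then gives 17. The last benzyl group is thus attached by substitution at the single remaining site instead of being carried in by the alkyne.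

**Step 3.** Dimerisation of the aldoketene and direct acylation of the ynol ether by the acid chloride could outrun the cycloaddition, because the ketene is generated in the presence of amine and amine hydrochloride. Fallback, setting out from 4 and coming back at 8: the ketene is generated without base by Wolff rearrangement. Commercial 4-(benzyloxy)phenylacetic acid F3 is converted with oxalyl chloride into 4-(benzyloxy)phenylacetyl chloride F4 and with diazomethane (2 equiv) into 1-[4-(benzyloxy)phenyl]-3-diazopropan-2-one F5. Irradiation of F5 (300 nm, CH2Cl2, rt) in the presence of 4 forms 7 at low stationary concentration, and 7 is trapped to give 8.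

**Step 1.** Propargyl–allenyl isomerisation of the doubly activated CH2 group of the product under the basic conditions, competing N-benzylation of the amine set free, and acid-catalysed hydration of the ynol ether on work-up could erode the alkylation. Fallback, setting out from 3 (made from 1) and 2 and coming back at 4: 3 is quenched with tributyltin chloride to give tributyl(methoxyethynyl)stannane F6, which is joined to 2 by a Stille coupling (Pd(PPh3)4, THF, 50 °C) under neutral conditions. The C–C bond is then made by palladium catalysis and not by SN2 attack of a basic acetylide.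

**Step 4.** β-Hydride transfer (reduction) from the primary alkyl Grignard reagent to the hindered carbonyl group, Wurtz coupling during its formation, and acid-induced opening of the strained product during hydrolysis are the likely losses. Fallback, setting out from 8 and coming back at 18: commercial 1-ethynyl-3-methoxybenzene F7 is deprotonated (n-BuLi, THF, −78 °C) to lithium (3-methoxyphenyl)acetylide F8, a small nucleophile without β-hydrogens. F8 adds to 8 to give 2,4-bis[4-(benzyloxy)benzyl]-3-methoxy-1-[(3-methoxyphenyl)ethynyl]cyclobut-2-en-1-ol F9, and dilute HCl converts F9 into 2,4-bis[4-(benzyloxy)benzyl]-3-[(3-methoxyphenyl)ethynyl]cyclobut-2-en-1-one F10. The thermal benzannulation of F10 with 4 under the conditions of step 5 should give 2,4,6-tris[4-(benzyloxy)benzyl]-3-methoxy-5-[(3-methoxyphenyl)ethynyl]phenol F11. Hydrogenation of F11 (H2, Pd/C) saturates the alkyne to the CH2–CH2 bridge and removes the three benzyl ethers in the same operation, giving 18 with no additional step.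

## Further compounds

F1 | step 5 | methoxyacetylene | COC#C
F2 | step 5 | 2,4-bis[4-(benzyloxy)benzyl]-5-methoxy-3-[2-(3-methoxyphenyl)ethyl]phenol | COc1cccc(CCc2c(Cc3ccc(OCc4ccccc4)cc3)c(O)cc(OC)c2Cc2ccc(OCc3ccccc3)cc2)c1
F3 | step 3 | 4-(benzyloxy)phenylacetic acid (commercial) | OC(=O)Cc1ccc(OCc2ccccc2)cc1
F4 | step 3 | 4-(benzyloxy)phenylacetyl chloride | ClC(=O)Cc1ccc(OCc2ccccc2)cc1
F5 | step 3 | 1-[4-(benzyloxy)phenyl]-3-diazopropan-2-one | [N-]=[N+]=CC(=O)Cc1ccc(OCc2ccccc2)cc1
F6 | step 1 | tributyl(methoxyethynyl)stannane | COC#C[Sn](CCCC)(CCCC)CCCC
F7 | step 4 | 1-ethynyl-3-methoxybenzene (commercial) | COc1cccc(C#C)c1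
F8 | step 4 | lithium (3-methoxyphenyl)acetylide | COc1cccc(C#C[Li])c1
F9 | step 4 | 2,4-bis[4-(benzyloxy)benzyl]-3-methoxy-1-[(3-methoxyphenyl)ethynyl]cyclobut-2-en-1-ol (mixture of diastereomers) | COC1=C(Cc2ccc(OCc3ccccc3)cc2)C(O)(C#Cc2cccc(OC)c2)C1Cc1ccc(OCc2ccccc2)cc1
F10 | step 4 | 2,4-bis[4-(benzyloxy)benzyl]-3-[(3-methoxyphenyl)ethynyl]cyclobut-2-en-1-one (racemic) | O=C1C(Cc2ccc(OCc3ccccc3)cc2)=C(C#Cc2cccc(OC)c2)C1Cc1ccc(OCc2ccccc2)cc1
F11 | step 4 | 2,4,6-tris[4-(benzyloxy)benzyl]-3-methoxy-5-[(3-methoxyphenyl)ethynyl]phenol | COc1cccc(C#Cc2c(Cc3ccc(OCc4ccccc4)cc3)c(O)c(Cc3ccc(OCc4ccccc4)cc3)c(OC)c2Cc2ccc(OCc3ccccc3)cc2)c1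
A1 | alternative 1 | 3-methoxy-5-[2-(3-methoxyphenyl)ethyl]phenol | COc1cccc(CCc2cc(O)cc(OC)c2)c1
A2 | alternative 1 | 4-hydroxybenzyl alcohol | OCc1ccc(O)cc1
A3 | alternative 1 | 4-methylidenecyclohexa-2,5-dien-1-one (p-quinone methide) | C=C1C=CC(=O)C=C1
A4 | alternative 2 | 3-(benzyloxy)-2,4,6-tris[4-(benzyloxy)benzyl]-5-methoxybenzyl bromide | BrCc1c(Cc2ccc(OCc3ccccc3)cc2)c(OCc2ccccc2)c(Cc2ccc(OCc3ccccc3)cc2)c(OC)c1Cc1ccc(OCc2ccccc2)cc1
A5 | alternative 2 | 3-methoxybenzyl bromide | COc1cccc(CBr)c1
A6 | alternative 2 | 1-(benzyloxy)-2,4,6-tris[4-(benzyloxy)benzyl]-3-methoxy-5-[2-(3-methoxyphenyl)ethyl]benzene | COc1cccc(CCc2c(Cc3ccc(OCc4ccccc4)cc3)c(OCc3ccccc3)c(Cc3ccc(OCc4ccccc4)cc3)c(OC)c2Cc2ccc(OCc3ccccc3)cc2)c1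
A7 | alternative 3 | 5-[2-(3-methoxyphenyl)ethyl]cyclohexane-1,3-dione | COc1cccc(CCC2CC(=O)CC(=O)C2)c1
A8 | alternative 3 | 2,4,6-tris[4-(benzyloxy)benzyl]-5-[2-(3-methoxyphenyl)ethyl]cyclohexane-1,3-dione (mixture of diastereomers) | O=C1C(Cc2ccc(OCc3ccccc3)cc2)C(=O)C(Cc2ccc(OCc3ccccc3)cc2)C(CCc2cccc(OC)c2)C1Cc1ccc(OCc2ccccc2)cc1
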